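Numbering the carbons as in prostanoic acid, the cyclopentane ring C8–C12 is cut into a three-carbon unit C8–C9–C10, in which the C9 carbinol is read as a ketone flanked by an electrophilic alkene carbon (C8) and an enolizable methyl group (C10), and a two-carbon unit C11–C12, read as the β- and α-carbons of an enal whose formyl carbon is C13. One amine-catalysed iminium–enamine domino Michael/Michael reaction of two achiral, acyclic partners, a β-silyl acrolein and ethyl 4-oxopent-2-enoate, closes the ring and sets C8, C11 and C12; silicon on C11 is the latent hydroxyl. Lactol Wittig and a final Horner–Wadsworth–Emmons olefination attach the side chains.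

Key step: step 2

Remark: compounds 1, 2, 5, 12, 15 and both enantiomers of the amine catalyst are taken as commercial; lactol 11 is an anomeric mixture and is written without configuration at the hemiacetal carbon.

Step 1
Reactants: 1 3,3-diethoxyprop-1-yne; 2 dimethylphenylsilane
Product: 4 (E)-3-(dimethylphenylsilyl)prop-2-enal, via vinylsilane acetal 3 (not isolated)
Conditions: Pt2[(CH2=CHSiMe2)2O]3 (0.1 mol %), P(tBu)3, THF, 0 °C to rt; then TsOH·H2O (cat.), acetone–H2O, rt
Reagents that add atoms: water, O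
Why: Platinum-catalysed hydrosilylation of the terminal alkyne (syn addition of Si–H, silicon to the terminal carbon, the bulky phosphine suppressing the internal isomer) should give the (E)-vinylsilane, and mild acetal hydrolysis then unmasks the enal without protodesilylation.

Step 2
Reactants: 4 (E)-3-(dimethylphenylsilyl)prop-2-enal; 5 ethyl (E)-4-oxopent-2-enoate
Product: 7 ethyl 2-[(1R,2S,3R)-3-(dimethylphenylsilyl)-2-formyl-5-oxocyclopentyl]acetate, via enamine Michael adduct 6 (not isolated)
Conditions: (R)-2-[diphenyl(trimethylsilyloxy)methyl]pyrrolidine (10 mol %), 4-nitrophenol, H2O (3 equiv), iPrOH, rt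
Reagents that add atoms: none
Why: The secondary amine condenses with enal 4 to an (E)-iminium ion, the enol of the methyl ketone of 5 adds through C10 to the β-carbon C11 on the face left open by the CPh2(OSiMe3) group, and the enamine 6 so formed adds through C12 to C8 of the tethered ene-keto ester before hydrolysis releases 7 and the amine. The closest known reaction type is the diarylprolinol silyl ether catalysed iminium–enamine domino Michael/Michael reaction (formal [3+2] cycloaddition) of enals with γ-keto-α,β-unsaturated esters. The one ring that closes (C8–C12) does so in the 5-exo-trig mode, C12 attacking C8 with the C8=C7 bond outside the ring, which should be preferred over 6-endo attack at C7. C11 (R) is controlled by the catalyst, C12 by the same shielding in the enamine and by the trans relation to the silyl group, and C8 by an envelope transition state that places CH2CO2Et trans to the formyl group; because C8 and C12 stay enolizable, the all-trans isomer is also the thermodynamic sink. The step needs chemoselective enolization (only the methyl group of 5 can enolize, helped by 4-nitrophenol) and a C11 substituent that cannot leave from the enamine, which the carbon–silicon bond secures.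

Step 3
Reactants: 7 ethyl 2-[(1R,2S,3R)-3-(dimethylphenylsilyl)-2-formyl-5-oxocyclopentyl]acetate
Product: 10 (3aR,4S,5R,6aS)-5-hydroxy-4-(hydroxymethyl)hexahydro-2H-cyclopenta[b]furan-2-one, via diol ester 8 (not isolated), via fluorosilyl lactone 9 (not isolated)
Conditions: LiAlH(OtBu)3, THF, 0 °C to rt; then aq HBF4, rt, concentrate; then K2CO3, KF, 30% H2O2, DMF–H2O, 40 °C
Reagents that add atoms: hydrogen peroxide, OO; tetrafluoroboric acid, [H+].F[B-](F)(F)F (fluorine on silicon in 9 only)
Why: LiAlH(OtBu)3 should reduce the aldehyde and deliver hydride to the cyclopentanone from the face anti to the adjacent CH2CO2Et arm (ester untouched), so the new C9 hydroxyl is cis to that arm and closes the cis-fused γ-lactone under HBF4, which also cleaves the phenyl–silicon bond by ipso-protodesilylation, and Tamao–Fleming oxidation of the fluorosilane then replaces silicon by hydroxyl with retention at C11.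

Step 4
Reactants: 10 (3aR,4S,5R,6aS)-5-hydroxy-4-(hydroxymethyl)hexahydro-2H-cyclopenta[b]furan-2-one
Product: 11 (3aR,4S,5R,6aS)-4-(hydroxymethyl)hexahydro-2H-cyclopenta[b]furan-2,5-diol
Conditions: iBu2AlH (4 equiv), THF, −78 °C; MeOH, then Na2SO4·10H2O, filter
Reagents that add atoms: none
Why: Partial reduction of the lactone with iBu2AlH at low temperature should stop at the aluminium hemiacetal (two equivalents are consumed by the free hydroxyls), and a non-aqueous quench keeps the polar lactol out of water.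

Step 5
Reactants: 11 (3aR,4S,5R,6aS)-4-(hydroxymethyl)hexahydro-2H-cyclopenta[b]furan-2,5-diol; 12 (4-carboxybutyl)triphenylphosphonium bromide
Product: 13 (Z)-7-[(1R,2S,3R,5S)-3,5-dihydroxy-2-(hydroxymethyl)cyclopentyl]hept-5-enoic acid
Conditions: 12 (4 equiv), KOtBu (8 equiv), THF, 0 °C; then 11, 0 °C to rt; aq HCl to pH 4
Reagents that add atoms: none
Why: Wittig reaction of the open hydroxy-aldehyde form of the lactol with the non-stabilized, lithium-free ylide should give the (Z)-alkene under kinetic control, and excess ylide tolerates the free hydroxyls.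

Step 6
Reactants: 13 (Z)-7-[(1R,2S,3R,5S)-3,5-dihydroxy-2-(hydroxymethyl)cyclopentyl]hept-5-enoic acid
Product: 14 (Z)-7-[(1R,2R,3R,5S)-2-formyl-3,5-dihydroxycyclopentyl]hept-5-enoic acid
Conditions: TEMPO (0.2 equiv), PhI(OAc)2 (1.1 equiv), CH2Cl2–MeCN, 0 °C to rt; crude product used at once
Reagents that add atoms: none
Why: The oxoammonium (TEMPO/PhI(OAc)2) oxidation is sterically selective for the primary alcohol over the two secondary ones and stops at the aldehyde without water, while C12 already has the stable trans,trans arrangement.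

Step 7
Reactants: 14 (Z)-7-[(1R,2R,3R,5S)-2-formyl-3,5-dihydroxycyclopentyl]hept-5-enoic acid; 15 dimethyl (2-oxoheptyl)phosphonate
Product: 16 15-keto-PGF2alpha, (Z)-7-[(1R,2R,3R,5S)-3,5-dihydroxy-2-[(E)-3-oxooct-1-enyl]cyclopentyl]hept-5-enoic acid
Conditions: LiCl, iPr2NEt, MeCN, 0 °C to rt; work-up at pH 4
Reagents that add atoms: none
Why: Horner–Wadsworth–Emmons olefination with the lithium-chelated ketophosphonate and a mild amine base should give the (E)-enone directly at the ketone oxidation level while sparing the β-hydroxy aldehyde from elimination.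

Compound list
1 | 3,3-diethoxyprop-1-yne | C#CC(OCC)OCC | starting material
2 | dimethylphenylsilane | C[SiH](C)c1ccccc1 | starting material
3 | (E)-(3,3-diethoxyprop-1-enyl)dimethylphenylsilane | CCOC(OCC)/C=C/[Si](C)(C)c1ccccc1 | intermediate (step 1, not isolated)
4 | (E)-3-(dimethylphenylsilyl)prop-2-enal | O=C/C=C/[Si](C)(C)c1ccccc1 | intermediate
5 | ethyl (E)-4-oxopent-2-enoate | CCOC(=O)/C=C/C(C)=O | starting material
6 | ethyl (2E,6R,7E)-6-(dimethylphenylsilyl)-8-[(2R)-2-[diphenyl(trimethylsilyloxy)methyl]pyrrolidin-1-yl]-4-oxoocta-2,7-dienoate | CCOC(=O)/C=C/C(=O)C[C@H](/C=C/N1CCC[C@@H]1C(O[Si](C)(C)C)(c1ccccc1)c1ccccc1)[Si](C)(C)c1ccccc1 | intermediate (step 2, not isolated)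
7 | ethyl 2-[(1R,2S,3R)-3-(dimethylphenylsilyl)-2-formyl-5-oxocyclopentyl]acetate | O=C[C@@H]1[C@@H](CC(=O)OCC)C(=O)C[C@H]1[Si](C)(C)c1ccccc1 | intermediate
8 | ethyl 2-[(1R,2S,3R,5S)-3-(dimethylphenylsilyl)-5-hydroxy-2-(hydroxymethyl)cyclopentyl]acetate | OC[C@@H]1[C@@H](CC(=O)OCC)[C@@H](O)C[C@H]1[Si](C)(C)c1ccccc1 | intermediate (step 3, not isolated)
9 | (3aR,4S,5R,6aS)-5-(fluorodimethylsilyl)-4-(hydroxymethyl)hexahydro-2H-cyclopenta[b]furan-2-one | OC[C@@H]1[C@@H](CC(=O)O2)[C@@H]2C[C@H]1[Si](C)(C)F | intermediate (step 3, not isolated)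
10 | (3aR,4S,5R,6aS)-5-hydroxy-4-(hydroxymethyl)hexahydro-2H-cyclopenta[b]furan-2-one | OC[C@@H]1[C@@H](CC(=O)O2)[C@@H]2C[C@H]1O | intermediate
11 | (3aR,4S,5R,6aS)-4-(hydroxymethyl)hexahydro-2H-cyclopenta[b]furan-2,5-diol (both anomers) | OC[C@@H]1[C@@H](CC(O)O2)[C@@H]2C[C@H]1O | intermediate
12 | (4-carboxybutyl)triphenylphosphonium bromide | OC(=O)CCCC[P+](c1ccccc1)(c1ccccc1)c1ccccc1.[Br-] | starting material
13 | (Z)-7-[(1R,2S,3R,5S)-3,5-dihydroxy-2-(hydroxymethyl)cyclopentyl]hept-5-enoic acid | OC[C@@H]1[C@@H](C/C=C\CCCC(=O)O)[C@@H](O)C[C@H]1O | intermediate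
14 | (Z)-7-[(1R,2R,3R,5S)-2-formyl-3,5-dihydroxycyclopentyl]hept-5-enoic acid | O=C[C@@H]1[C@@H](C/C=C\CCCC(=O)O)[C@@H](O)C[C@H]1O | intermediate
15 | dimethyl (2-oxoheptyl)phosphonate | CCCCCC(=O)CP(=O)(OC)OC | starting material
16 | 15-keto-PGF2alpha, (Z)-7-[(1R,2R,3R,5S)-3,5-dihydroxy-2-[(E)-3-oxooct-1-enyl]cyclopentyl]hept-5-enoic acid | CCCCCC(=O)/C=C/[C@@H]1[C@@H](C/C=C\CCCC(=O)O)[C@@H](O)C[C@H]1O | target

Total step count: 7. Longest linear sequence: 7 steps (1 to 16).

Steps most likely to fail

Step 6 (this fallback also replaces step 7). The oxidation may run on to the acid or touch a secondary hydroxyl, and the free β-hydroxy aldehyde may lose the C11 hydroxyl by elimination before or during olefination. The fallback sets out from 13 and comes back at 16. Silylation of 13 with Et3SiCl and imidazole in DMF, with cleavage of the silyl ester on aqueous K2CO3 work-up, should give (Z)-7-[(1R,2S,3R,5S)-3,5-bis(triethylsilyloxy)-2-(triethylsilyloxymethyl)cyclopentyl]hept-5-enoic acid F1. HF·pyridine buffered with pyridine in THF at 0 °C should remove only the primary silyl ether to give (Z)-7-[(1R,2S,3R,5S)-2-(hydroxymethyl)-3,5-bis(triethylsilyloxy)cyclopentyl]hept-5-enoic acid F2. Dess–Martin periodinane with NaHCO3 in CH2Cl2 then gives (Z)-7-[(1R,2R,3R,5S)-2-formyl-3,5-bis(triethylsilyloxy)cyclopentyl]hept-5-enoic acid F3, which has no free β-hydroxyl. Olefination with 15 (LiCl, iPr2NEt, MeCN) gives (Z)-7-[(1R,2R,3R,5S)-2-[(E)-3-oxooct-1-enyl]-3,5-bis(triethylsilyloxy)cyclopentyl]hept-5-enoic acid F4, and HF·pyridine in THF at rt removes both silyl ethers to give 16.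

Step 4. The unprotected diol may consume the hydride unevenly, so that over-reduction to the tetraol or incomplete conversion occurs, and the very polar lactol may be lost on isolation. The fallback sets out from 10 and comes back at 13. tBuMe2SiCl and imidazole in DMF give (3aR,4S,5R,6aS)-5-(tert-butyldimethylsilyloxy)-4-[(tert-butyldimethylsilyloxy)methyl]hexahydro-2H-cyclopenta[b]furan-2-one F5. iBu2AlH in toluene at −78 °C gives the corresponding lactol (3aR,4S,5R,6aS)-5-(tert-butyldimethylsilyloxy)-4-[(tert-butyldimethylsilyloxy)methyl]hexahydro-2H-cyclopenta[b]furan-2-ol F6. Wittig reaction with the ylide from 12 and KOtBu gives (Z)-7-[(1R,2S,3R,5S)-3-(tert-butyldimethylsilyloxy)-2-[(tert-butyldimethylsilyloxy)methyl]-5-hydroxycyclopentyl]hept-5-enoic acid F7, and Bu4NF in THF removes both silyl ethers to give 13.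

Step 2. Enolization of the methyl ketone may be too slow, so that the enal oligomerizes or the cascade stalls after the first conjugate addition. The fallback sets out from 4 and comes back at 7; it uses a more acidic β-keto ester donor with a removable activating group on C10. Decarboxylative acylation of potassium 3-tert-butoxy-3-oxopropanoate with ethyl (E)-4-chloro-4-oxobut-2-enoate (MgCl2, Et3N, MeCN) gives 1-tert-butyl 6-ethyl (E)-3-oxohex-4-enedioate F8. F8 should undergo the same amine-catalysed Michael/Michael sequence with 4, with the same (R)-amine, to give tert-butyl 5-(dimethylphenylsilyl)-3-(2-ethoxy-2-oxoethyl)-4-formyl-2-oxocyclopentane-1-carboxylate F9, with the ring configuration of 7 at the other three centres. TsOH (cat.) in toluene at 80 °C then removes the activating ester by dealkylative decarboxylation to give 7.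

Further compounds
F1 | step 6 | (Z)-7-[(1R,2S,3R,5S)-3,5-bis(triethylsilyloxy)-2-(triethylsilyloxymethyl)cyclopentyl]hept-5-enoic acid | CC[Si](CC)(CC)OC[C@@H]1[C@@H](C/C=C\CCCC(=O)O)[C@@H](O[Si](CC)(CC)CC)C[C@H]1O[Si](CC)(CC)CC
F2 | step 6 | (Z)-7-[(1R,2S,3R,5S)-2-(hydroxymethyl)-3,5-bis(triethylsilyloxy)cyclopentyl]hept-5-enoic acid | OC[C@@H]1[C@@H](C/C=C\CCCC(=O)O)[C@@H](O[Si](CC)(CC)CC)C[C@H]1O[Si](CC)(CC)CC
F3 | step 6 | (Z)-7-[(1R,2R,3R,5S)-2-formyl-3,5-bis(triethylsilyloxy)cyclopentyl]hept-5-enoic acid | O=C[C@@H]1[C@@H](C/C=C\CCCC(=O)O)[C@@H](O[Si](CC)(CC)CC)C[C@H]1O[Si](CC)(CC)CC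
F4 | step 6 | (Z)-7-[(1R,2R,3R,5S)-2-[(E)-3-oxooct-1-enyl]-3,5-bis(triethylsilyloxy)cyclopentyl]hept-5-enoic acid | CCCCCC(=O)/C=C/[C@@H]1[C@@H](C/C=C\CCCC(=O)O)[C@@H](O[Si](CC)(CC)CC)C[C@H]1O[Si](CC)(CC)CC
F5 | step 4 | (3aR,4S,5R,6aS)-5-(tert-butyldimethylsilyloxy)-4-[(tert-butyldimethylsilyloxy)methyl]hexahydro-2H-cyclopenta[b]furan-2-one | CC(C)(C)[Si](C)(C)OC[C@@H]1[C@@H](CC(=O)O2)[C@@H]2C[C@H]1O[Si](C)(C)C(C)(C)C
F6 | step 4 | (3aR,4S,5R,6aS)-5-(tert-butyldimethylsilyloxy)-4-[(tert-butyldimethylsilyloxy)methyl]hexahydro-2H-cyclopenta[b]furan-2-ol (both anomers) | CC(C)(C)[Si](C)(C)OC[C@@H]1[C@@H](CC(O)O2)[C@@H]2C[C@H]1O[Si](C)(C)C(C)(C)C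
F7 | step 4 | (Z)-7-[(1R,2S,3R,5S)-3-(tert-butyldimethylsilyloxy)-2-[(tert-butyldimethylsilyloxy)methyl]-5-hydroxycyclopentyl]hept-5-enoic acid | CC(C)(C)[Si](C)(C)OC[C@@H]1[C@@H](C/C=C\CCCC(=O)O)[C@@H](O)C[C@H]1O[Si](C)(C)C(C)(C)C
F8 | step 2 | 1-tert-butyl 6-ethyl (E)-3-oxohex-4-enedioate | CCOC(=O)/C=C/C(=O)CC(=O)OC(C)(C)C
F9 | step 2 | tert-butyl 5-(dimethylphenylsilyl)-3-(2-ethoxy-2-oxoethyl)-4-formyl-2-oxocyclopentane-1-carboxylate (ring configuration as in 7, ester-bearing carbon unassigned) | O=C[C@@H]1[C@@H](CC(=O)OCC)C(=O)C(C(=O)OC(C)(C)C)[C@H]1[Si](C)(C)c1ccccc1
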